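**Retrosynthetic overview**
- Late stage: the C7 acetate, the C18 methyl (Negishi coupling on a C4 enol triflate) and the 7α,8α-diol (osmylation of a Δ7 alkene) are removed; the butenolide is cut at C12–C13 (intermolecular Heck reaction of a C9 vinyl group with 4-bromofuran-2(5H)-one).
- Key disconnection C8–C9: ring B is closed by a 6-exo Heck cyclisation of a (Z)-alkenyl iodide (C7=C8–iodide) onto a (Z)-but-2-en-2-yl group (C9=C11) carried by ring A.
- Enabling feature: C9 is a quaternary ring-B carbon bearing the C11=C12 double bond, and C8 is an oxygenated carbon cis-vicinal to the C7 oxygen. C8 can therefore be an sp2 alkenyl-palladium carbon; C9, having no hydrogen, forces β-hydride elimination towards C12; and the Δ7 alkene left in ring B is the latent cis-7,8-diol.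
- The cyclisation substrate is assembled in one operation from three pieces: 2-methylcyclohex-2-en-1-one (ring A, C5, C10), a (Z)-but-2-en-2-yl metal (C9, C11, C12, C20) and (Z)-3-iodobut-2-enal (C6–C8, C17).
- Ring order: ring A (bought) → ring B (step 4) → butenolide ring (bought, attached in step 5).

Key step: step 4

Remark: locants follow clerodane numbering (C1–C20) and β is the face of the C5 methyl group; it is assumed that the antipode of the chiral phosphoramidite ligand L* (O,O′-(1,1′-binaphthalene-2,2′-diyl) N,N-bis(1-phenylethyl)phosphoramidite) can be chosen so that the conjugate addition of step 3 gives the (R)-configured ring stereocentre.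

Step 1
Reactants: 1 but-2-yn-1-ol
Product: 3 (Z)-3-iodobut-2-en-1-ol, via sodium alkenylalanate 2 (not isolated)
Conditions: NaAlH2(OCH2CH2OMe)2, THF, 0 °C → rt; then I2, −78 → 0 °C
Reagents that add atoms: iodine [I][I]
Why: Hydroxyl-directed trans-hydroalumination of the propargylic alcohol places aluminium on C3 in a five-membered alanate, and iodinolysis of the C–Al bond with retention should give the Z-iodoalkene (hydroalumination–iodination).

Step 2
Reactants: 3 (Z)-3-iodobut-2-en-1-ol
Product: 4 (Z)-3-iodobut-2-enal
Conditions: MnO2, CH2Cl2, rt, dark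
Reagents that add atoms: none
Why: MnO2 oxidises the allylic alcohol to the enal without touching the C–iodine bond or the Z geometry (allylic oxidation); the aldehyde is used at once.

Step 3
Reactants: 5 (Z)-2-bromobut-2-ene; 6 2-methylcyclohex-2-en-1-one; 4 (Z)-3-iodobut-2-enal
Product: 10 (2S,3R)-3-[(Z)-but-2-en-2-yl]-2-[(1S,2Z)-1-hydroxy-3-iodobut-2-en-1-yl]-2-methylcyclohexan-1-one, via (E)-but-2-en-2-yllithium 7 (not isolated), via (Z)-but-2-en-2-yl(dimethyl)alane 8 (not isolated), via dimethylaluminium enolate 9 (not isolated)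
Conditions: 5, t-BuLi (2 equiv), Et2O, −78 °C; Me2AlCl, −78 → −30 °C; 6, Cu(OTf)2 (5 mol %), L* (10 mol %), −30 °C; then 4, −78 °C; aq. NH4Cl
Reagents that add atoms: none
Why: Lithium–bromine exchange and transmetalation to aluminium keep the alkene geometry, the copper–phosphoramidite catalyst delivers the alkenyl group to one face of the enone (sets C10), and the tetrasubstituted enolate adds to the aldehyde anti to the new C10 substituent through a chair Zimmerman–Traxler transition state with the aldehyde residue equatorial, which should set C5 (C6 trans to C9) and C6 (hydroxyl syn to the C5 methyl) (tandem copper-catalysed asymmetric conjugate addition–aldol reaction).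

Step 4
Reactants: 10 aldol adduct
Product: 11 (4aR,5R,8S,8aS)-5-ethenyl-8-hydroxy-5,6,8a-trimethyl-3,4,4a,5,8,8a-hexahydronaphthalen-1(2H)-one
Conditions: Pd(OAc)2 (10 mol %), PPh3 (20 mol %), KOAc, DMF, 70 °C
Reagents that add atoms: none
Why: Zerovalent palladium inserts into the C8–iodine bond of the Z-alkenyl iodide with retention, the C8–Pd bond adds syn across C9=C11 to forge the C8–C9 bond, and the C11–Pd species, which has β-hydrogens only on C12 because C9 is now quaternary, eliminates to the C11=C12 vinyl group (intramolecular Mizoroki–Heck reaction). The closest known reaction type is the quaternary-centre-forming Heck cyclisation of alkenyl iodides onto trisubstituted alkenes. Ring B is closed in the 6-exo-trig mode onto ring A, whose C5/C10 trans relationship already fixes a trans-fused decalin. The new C9 stereocentre is controlled by 1,3-allylic strain: because C12 is cis to C10 in the Z-butenyl group, the C10–H bond must eclipse the alkene plane, C5 and C1 then lie on opposite faces, and C8, tethered through C6 and C5, can only reach the face on the C5 side, which should place the C9 methyl axial (cis to the C5 methyl) and the vinyl group equatorial. The step needs 6-exo over 7-endo closure and a single direction of β-hydride elimination; the shorter tether and the absence of hydrogen on C9 secure both, and the mild base KOAc spares the β-hydroxy ketone from retro-aldol cleavage.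

Step 5
Reactants: 11 bicyclic hydroxy ketone; 12 4-bromofuran-2(5H)-one
Product: 13 (4aR,5R,8S,8aS)-8-hydroxy-5,6,8a-trimethyl-5-[(E)-2-(5-oxo-2,5-dihydrofuran-3-yl)ethenyl]-3,4,4a,5,8,8a-hexahydronaphthalen-1(2H)-one
Conditions: Pd(OAc)2 (10 mol %), P(o-tolyl)3 (20 mol %), KOAc, DMF, 90 °C
Reagents that add atoms: none
Why: Zerovalent palladium inserts into the C–Br bond of the β-bromobutenolide, the alkenylpalladium adds to the terminal carbon of the C9 vinyl group and syn β-hydride elimination should give the E-configured C11=C12 bond, while the trisubstituted Δ7 alkene is too hindered to react (intermolecular Heck reaction).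

Step 6
Reactants: 13 hydroxy ketone with dienyl butenolide
Product: 14 6β-acetoxy-4-oxo-18-norcleroda-7,11E,13-trien-15,16-olide
Conditions: Ac2O, pyridine, DMAP (cat.), CH2Cl2, 0 °C → rt
Reagents that add atoms: acetic anhydride CC(=O)OC(C)=O
Why: Acylation of the only hydroxyl group installs the C6 acetate of the target and blocks O6 before the triflation (DMAP-catalysed esterification).

Step 7
Reactants: 14 acetoxy ketone
Product: 15 6β-acetoxy-4-(trifluoromethanesulfonyloxy)-18-norcleroda-3,7,11E,13-tetraen-15,16-olide
Conditions: Tf2O, 2,6-di-tert-butyl-4-methylpyridine, CH2Cl2, 0 °C → rt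
Reagents that add atoms: trifluoromethanesulfonic anhydride O=S(=O)(OS(=O)(=O)C(F)(F)F)C(F)(F)F
Why: O-Triflation of the ketone and loss of a C3 proton to the hindered base give the enol triflate, whose regiochemistry is fixed because C5 is quaternary; the non-basic conditions spare the acetate and the butenolide, and the electron-poor enol triflate masks the future C3=C4 bond against osmylation (ketone to enol triflate with Tf2O and a hindered pyridine).

Step 8
Reactants: 15 enol triflate
Product: 16 6β-acetoxy-7α,8α-dihydroxy-4-(trifluoromethanesulfonyloxy)-18-norcleroda-3,11E,13-trien-15,16-olide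
Conditions: OsO4 (5 mol %), NMO, acetone–H2O, 0 °C → rt
Reagents that add atoms: osmium tetroxide O=[Os](=O)(=O)=O; 4-methylmorpholine N-oxide C[N+]1([O-])CCOCC1; water O
Why: The trisubstituted Δ7 alkene is the most electron-rich olefin (enol triflate and dienyl lactone are deactivated), and OsO4 should add to its α face, anti to the axial C5 and C9 methyl groups and to the allylic C6 acetoxy group, which sets C7 (α-OH) and C8 (α-OH, β-methyl) together (catalytic syn-dihydroxylation).

Step 9
Reactants: 16 diol enol triflate
Product: 17 6β-acetoxy-7α,8α-dihydroxycleroda-3,11E,13-trien-15,16-olide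
Conditions: Me2Zn, Pd(PPh3)4 (5 mol %), THF, 0 → 50 °C
Reagents that add atoms: dimethylzinc C[Zn]C
Why: Oxidative addition of zerovalent palladium into the enol triflate, transmetalation from zinc and reductive elimination install the C18 methyl on C4 with the C3=C4 bond in place, the free hydroxyl groups only consuming Me2Zn as zinc alkoxides (Negishi coupling).

Step 10
Reactants: 17 monoacetate diol
Product: 18 (5R,6R,7S,8R,9R,10S)-6β,7α-diacetoxy-8α-hydroxycleroda-3,11E,13-trien-15,16-olide
Conditions: Ac2O, pyridine, 0 °C → rt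
Reagents that add atoms: acetic anhydride CC(=O)OC(C)=O
Why: The equatorial secondary C7 hydroxyl is acetylated while the tertiary axial C8 hydroxyl next to the C9 quaternary centre should not react, and any O6/O7 acetyl migration in steps 8 and 9 converges on the same diacetate (selective esterification).

**Compound list**
1 | but-2-yn-1-ol | CC#CCO | starting material
2 | sodium 2,2-bis(2-methoxyethoxy)-3-methyl-2,5-dihydro-1,2-oxaluminol-2-uide (cyclic alkenylalanate) | CC1=CCO[Al-]1(OCCOC)OCCOC.[Na+] | intermediate
3 | (Z)-3-iodobut-2-en-1-ol | I/C(C)=C\CO | intermediate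
4 | (Z)-3-iodobut-2-enal | I/C(C)=C\C=O | intermediate
5 | (Z)-2-bromobut-2-ene (Br cis to the C4 methyl) | C/C=C(/C)Br | starting material
6 | 2-methylcyclohex-2-en-1-one | CC1=CCCCC1=O | starting material
7 | (E)-but-2-en-2-yllithium | C/C=C(/C)[Li] | intermediate
8 | (Z)-but-2-en-2-yl(dimethyl)alane | C/C=C(/C)[Al](C)C | intermediate
9 | dimethylaluminium (R)-3-[(Z)-but-2-en-2-yl]-2-methylcyclohex-1-en-1-olate | CC1=C(O[Al](C)C)CCC[C@@H]1/C(C)=C\C | intermediate
10 | (2S,3R)-3-[(Z)-but-2-en-2-yl]-2-[(1S,2Z)-1-hydroxy-3-iodobut-2-en-1-yl]-2-methylcyclohexan-1-one | I/C(C)=C\[C@H](O)[C@@]1(C)C(=O)CCC[C@@H]1/C(C)=C\C | intermediate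
11 | (4aR,5R,8S,8aS)-5-ethenyl-8-hydroxy-5,6,8a-trimethyl-3,4,4a,5,8,8a-hexahydronaphthalen-1(2H)-one (trans-fused; 4-oxo, 5β-Me, 6β-OH, Δ7, 8-Me, 9β-Me, 9α-vinyl, 10α-H) | O[C@H]1C=C(C)[C@](C)(C=C)[C@H]2CCCC(=O)[C@]12C | intermediate
12 | 4-bromofuran-2(5H)-one | O=C1C=C(Br)CO1 | starting material
13 | (4aR,5R,8S,8aS)-8-hydroxy-5,6,8a-trimethyl-5-[(E)-2-(5-oxo-2,5-dihydrofuran-3-yl)ethenyl]-3,4,4a,5,8,8a-hexahydronaphthalen-1(2H)-one | O[C@H]1C=C(C)[C@](C)(/C=C/C3=CC(=O)OC3)[C@H]2CCCC(=O)[C@]12C | intermediate
14 | 6β-acetoxy-4-oxo-18-norcleroda-7,11E,13-trien-15,16-olide | CC(=O)O[C@H]1C=C(C)[C@](C)(/C=C/C3=CC(=O)OC3)[C@H]2CCCC(=O)[C@]12C | intermediate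
15 | 6β-acetoxy-4-(trifluoromethanesulfonyloxy)-18-norcleroda-3,7,11E,13-tetraen-15,16-olide | CC(=O)O[C@H]1C=C(C)[C@](C)(/C=C/C3=CC(=O)OC3)[C@H]2CCC=C(OS(=O)(=O)C(F)(F)F)[C@]12C | intermediate
16 | 6β-acetoxy-7α,8α-dihydroxy-4-(trifluoromethanesulfonyloxy)-18-norcleroda-3,11E,13-trien-15,16-olide | CC(=O)O[C@H]1[C@H](O)[C@](C)(O)[C@](C)(/C=C/C3=CC(=O)OC3)[C@H]2CCC=C(OS(=O)(=O)C(F)(F)F)[C@]12C | intermediate
17 | 6β-acetoxy-7α,8α-dihydroxycleroda-3,11E,13-trien-15,16-olide | CC(=O)O[C@H]1[C@H](O)[C@](C)(O)[C@](C)(/C=C/C3=CC(=O)OC3)[C@H]2CCC=C(C)[C@]12C | intermediate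
18 | (5R,6R,7S,8R,9R,10S)-6β,7α-diacetoxy-8α-hydroxycleroda-3,11E,13-trien-15,16-olide (CNP0383656.1) | CC(=O)O[C@H]1[C@H](OC(C)=O)[C@](C)(O)[C@](C)(/C=C/C2=CC(=O)OC2)[C@H]2CCC=C(C)[C@]12C | target

**Totals**
Total step count: 10. Longest linear sequence: 10 steps (1 → 3 → 4 → 10 → 11 → 13 → 14 → 15 → 16 → 17 → 18).

**Steps most likely to fail**

Step 3. Leftover alkenylalane may consume the sensitive iodoenal by 1,2-addition, the aluminium aldolate may undergo retro-aldol cleavage, or facial control in the one-pot aldol may be poor. The fallback separates the two events. It sets out from the aluminium enolate 9, generated as in step 3 but without aldehyde. The enolate is silylated with Me3SiCl/Et3N to the trimethylsilyl enol ether F1, which is isolated and freed from aluminium and copper residues. MeLi in THF at 0 °C then releases the lithium enolate F2, which is added to 4 at −78 °C. The closed lithium aldol transition state should give the same adduct, and the fallback comes back to the route at 10.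

Step 7. The C6 acetoxy group may participate at the activated C4 carbonyl, the allylic acetate may ionise under the acidic conditions, or the hindered ketone may enolise too slowly. The fallback installs C18 without a triflate and sets out from 14. Osmylation (OsO4 cat., NMO) gives the 7α,8α-diol ketone F3. Ac2O/pyridine gives the 6β,7α-diacetate ketone F4. Methylenation with Zn, CH2Br2 and TiCl4 (THF/CH2Cl2, 0 °C), which is ketone-selective in the presence of esters, gives the exocyclic 4(18)-alkene F5. RhCl3·3H2O (cat.) in EtOH at 60 °C isomerises this to the endocyclic C3=C4 alkene, the only possible direction because C5 has no hydrogen. The fallback comes back to the route at 18.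

Step 8. Osmylation may compete at the C11=C12 bond of the dienyl lactone, or the hindered Δ7 alkene may react too slowly. The fallback protects the diene and sets out from 15. Fe2(CO)9 in benzene at 45 °C gives the tricarbonyliron η4-diene complex F6 (C11–C14 bound to iron; the two faces of complexation are inconsequential). Stoichiometric OsO4 with pyridine in THF at −20 °C, followed by aqueous NaHSO3, hydroxylates the only free electron-rich alkene to give the diol complex F7. Me3NO in acetone at rt removes the iron, and the fallback comes back to the route at 16.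

**Further compounds**
F1 | step 3 | trimethylsilyl enol ether, (R)-{3-[(Z)-but-2-en-2-yl]-2-methylcyclohex-1-en-1-yl}oxy(trimethyl)silane | CC1=C(O[Si](C)(C)C)CCC[C@@H]1/C(C)=C\C
F2 | step 3 | lithium (R)-3-[(Z)-but-2-en-2-yl]-2-methylcyclohex-1-en-1-olate | CC1=C(O[Li])CCC[C@@H]1/C(C)=C\C
F3 | step 7 | 6β-acetoxy-7α,8α-dihydroxy-4-oxo-18-norcleroda-11E,13-dien-15,16-olide | CC(=O)O[C@H]1[C@H](O)[C@](C)(O)[C@](C)(/C=C/C3=CC(=O)OC3)[C@H]2CCCC(=O)[C@]12C
F4 | step 7 | 6β,7α-diacetoxy-8α-hydroxy-4-oxo-18-norcleroda-11E,13-dien-15,16-olide | CC(=O)O[C@H]1[C@H](OC(C)=O)[C@](C)(O)[C@](C)(/C=C/C3=CC(=O)OC3)[C@H]2CCCC(=O)[C@]12C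
F5 | step 7 | 6β,7α-diacetoxy-8α-hydroxycleroda-4(18),11E,13-trien-15,16-olide | CC(=O)O[C@H]1[C@H](OC(C)=O)[C@](C)(O)[C@](C)(/C=C/C3=CC(=O)OC3)[C@H]2CCCC(=C)[C@]12C
F6 | step 8 | tricarbonyliron η4-(C11–C14) complex of 15 (written as ligand plus Fe(CO)3) | CC(=O)O[C@H]1C=C(C)[C@](C)(/C=C/C3=CC(=O)OC3)[C@H]2CCC=C(OS(=O)(=O)C(F)(F)F)[C@]12C.[Fe].[C-]#[O+].[C-]#[O+].[C-]#[O+]
F7 | step 8 | tricarbonyliron η4-(C11–C14) complex of 16 (written as ligand plus Fe(CO)3) | CC(=O)O[C@H]1[C@H](O)[C@](C)(O)[C@](C)(/C=C/C3=CC(=O)OC3)[C@H]2CCC=C(OS(=O)(=O)C(F)(F)F)[C@]12C.[Fe].[C-]#[O+].[C-]#[O+].[C-]#[O+]
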